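**Plan**

- Retrosynthesis: each trans-2,3-diaryl-2,3-dihydrobenzofuran is cut at O1–C7a and C3–C3a, first in the upper ring (the one carrying the 4-hydroxyphenyl group), then in the lower ring. Each cut removes the benzo ring as a 3-oxy-5-styrylbenzyne and leaves O1–C2–C3 as a trans-stilbene oxide.
- Enabling feature: in both benzofurans C3a lies between two oxygenated carbons (C7a–O1 and C4–OH, a resorcinol ring) and C3 is benzylic. The C4 oxygen polarises the C7a≡C3a aryne so that an epoxide oxygen adds at C7a and the carbanion appears at C3a, next to the ionising C3.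
- Forward: aldehyde 8 is made once and gives two aryne precursors. Precursor 11 carries the styryl phenol as a triflate, because that arm becomes the second epoxide. Precursor 13 carries it as a benzyl ether, because that arm is the stilbene of the target. Stilbene 18 → (R,R)-epoxide 19 → lower ring with 11 (dimer 21) → (S,S)-epoxide 22 → upper ring with 13 (trimer 24) → deprotection.
- Stereochemistry: two Shi epoxidations with enantiomeric ketones fix C2′ and C2, whose C–O bonds are never broken. C3′ and C3 follow from retentive, trans-selective ring closure. All E-alkenes come from Horner–Wadsworth–Emmons reactions.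
- Helpers: aryl triflates on the catechol oxygens and on the phenol oxygen of the C2 aryl group suppress the competing benzylic C–O cleavage and are hydrolysed at the end. Benzyl ethers carry the other phenols.

Key step: step 16

Remark: locants O1 to C7a refer to each 2,3-dihydro-1-benzofuran, primed locants to the lower ring (the one bearing the catechol). Tf = trifluoromethanesulfonyl (triflyl), Bn = benzyl. Compounds 1, 9, 14, 16 and both enantiomers of the Shi ketone are taken as commercial.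

**Route**

Step 1
Reactants: 1 4-bromo-3,5-dihydroxybenzoic acid
Product: 2 2-bromo-5-(hydroxymethyl)benzene-1,3-diol
Conditions: BH3·THF (excess), THF, 0 → 60 °C; MeOH, then aq. HCl work-up
Reagents that add atoms: none
Why: Borane reduction of a carboxylic acid is chemoselective, leaves the aryl bromide alone and only transiently borylates the phenols; no stereocentre is involved.

Step 2
Reactants: 2 2-bromo-5-(hydroxymethyl)benzene-1,3-diol
Product: 3 2-bromo-1,3-bis(trimethylsilyloxy)-5-[(trimethylsilyloxy)methyl]benzene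
Conditions: (Me3Si)2NH, cat. (NH4)2SO4, 110 °C; evaporation
Reagents that add atoms: hexamethyldisilazane, C[Si](C)(C)N[Si](C)(C)C
Why: Exhaustive O-silylation with hexamethyldisilazane installs the two aryl silyl ethers needed for the silyl shift of step 3 and masks the benzylic alcohol.

Step 3
Reactants: 3 2-bromo-1,3-bis(trimethylsilyloxy)-5-[(trimethylsilyloxy)methyl]benzene
Product: 6 3-hydroxy-5-(hydroxymethyl)-2-(trimethylsilyl)phenyl trifluoromethanesulfonate, via lithium phenoxide 4 (not isolated), via bis-silyl triflate 5 (not isolated)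
Conditions: n-BuLi, THF, −78 °C; Tf2O, −78 → 0 °C; then citric acid, MeOH, rt
Reagents that add atoms: trifluoromethanesulfonic anhydride, FC(F)(F)S(=O)(=O)OS(=O)(=O)C(F)(F)F
Why: Bromine–lithium exchange gives an aryllithium flanked by two silyloxy groups; a single 1,3-O→C silyl shift (retro-Brook rearrangement) desymmetrises the resorcinol to a C-silyl lithium phenoxide that is trapped as the triflate, and mild acid methanolysis removes the two remaining O-silyl groups.

Step 4
Reactants: 6 3-hydroxy-5-(hydroxymethyl)-2-(trimethylsilyl)phenyl trifluoromethanesulfonate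
Product: 7 5-formyl-3-hydroxy-2-(trimethylsilyl)phenyl trifluoromethanesulfonate
Conditions: activated MnO2 (excess), CH2Cl2, rt
Reagents that add atoms: none
Why: MnO2 oxidises the benzylic alcohol selectively to the aldehyde, and the hindered, triflate-deactivated phenol should survive.

Step 5
Reactants: 7 5-formyl-3-hydroxy-2-(trimethylsilyl)phenyl trifluoromethanesulfonate
Product: 8 3-(benzyloxy)-5-formyl-2-(trimethylsilyl)phenyl trifluoromethanesulfonate
Conditions: BnOH, PPh3, DIAD, THF, 0 °C → rt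
Reagents that add atoms: benzyl alcohol, OCc1ccccc1
Why: Mitsunobu etherification benzylates the phenol under nearly neutral conditions, which avoids a base-triggered C→O silyl shift and premature aryne release from the ortho-silyl aryl triflate.

Step 6
Reactants: 9 diethyl (4-hydroxybenzyl)phosphonate
Product: 10 4-[(diethoxyphosphoryl)methyl]phenyl trifluoromethanesulfonate
Conditions: PhNTf2, Et3N, CH2Cl2, 0 °C → rt
Reagents that add atoms: N-phenylbis(trifluoromethanesulfonimide), O=S(=O)(N(c1ccccc1)S(=O)(=O)C(F)(F)F)C(F)(F)F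
Why: Phenol triflation with PhNTf2 is chemoselective in the presence of the phosphonate ester, whose P=O group would be activated by Tf2O.

Step 7
Reactants: 8 3-(benzyloxy)-5-formyl-2-(trimethylsilyl)phenyl trifluoromethanesulfonate, 10 4-[(diethoxyphosphoryl)methyl]phenyl trifluoromethanesulfonate
Product: 11 3-(benzyloxy)-5-[(E)-2-[4-(triflyloxy)phenyl]ethenyl]-2-(trimethylsilyl)phenyl trifluoromethanesulfonate
Conditions: 10, KN(SiMe3)2, THF, −78 °C; then 8, −78 → 0 °C
Reagents that add atoms: none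
Why: Horner–Wadsworth–Emmons olefination of a benzylphosphonate anion with an aromatic aldehyde gives the E-stilbene, and pre-forming the anion keeps free base away from the silyl triflate.

Step 8
Reactants: 9 diethyl (4-hydroxybenzyl)phosphonate
Product: 12 diethyl [4-(benzyloxy)benzyl]phosphonate
Conditions: BnBr, K2CO3, acetone, reflux
Reagents that add atoms: benzyl bromide, BrCc1ccccc1
Why: Williamson etherification of the phenoxide with benzyl bromide; K2CO3 is too weak a base to deprotonate the phosphonate methylene, so only O-alkylation should occur.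

Step 9
Reactants: 8 3-(benzyloxy)-5-formyl-2-(trimethylsilyl)phenyl trifluoromethanesulfonate, 12 diethyl [4-(benzyloxy)benzyl]phosphonate
Product: 13 3-(benzyloxy)-5-[(E)-2-[4-(benzyloxy)phenyl]ethenyl]-2-(trimethylsilyl)phenyl trifluoromethanesulfonate
Conditions: 12, KN(SiMe3)2, THF, −78 °C; then 8, −78 → 0 °C
Reagents that add atoms: none
Why: Horner–Wadsworth–Emmons olefination gives the E-stilbene as in step 7; the benzyl ether is chosen here because this arm remains the stilbene of the target and needs a protecting group only, not an electron-withdrawing control element.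

Step 10
Reactants: 14 3,4-dihydroxybenzaldehyde
Product: 15 4-formyl-1,2-phenylene bis(trifluoromethanesulfonate)
Conditions: Tf2O, pyridine, CH2Cl2, 0 °C
Reagents that add atoms: trifluoromethanesulfonic anhydride, FC(F)(F)S(=O)(=O)OS(=O)(=O)C(F)(F)F
Why: Standard double O-triflation of a catechol; the triflates later serve as the electron-withdrawing control elements of step 14.

Step 11
Reactants: 16 3,5-bis(benzyloxy)benzyl bromide
Product: 17 diethyl [3,5-bis(benzyloxy)benzyl]phosphonate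
Conditions: P(OEt)3 (neat), 130 °C
Reagents that add atoms: triethyl phosphite, CCOP(OCC)OCC
Why: Michaelis–Arbuzov reaction of a reactive benzylic bromide.

Step 12
Reactants: 15 4-formyl-1,2-phenylene bis(trifluoromethanesulfonate), 17 diethyl [3,5-bis(benzyloxy)benzyl]phosphonate
Product: 18 4-[(E)-2-[3,5-bis(benzyloxy)phenyl]ethenyl]-1,2-phenylene bis(trifluoromethanesulfonate)
Conditions: 17, KN(SiMe3)2, THF, −78 °C; then 15, −78 → 0 °C
Reagents that add atoms: none
Why: Horner–Wadsworth–Emmons olefination should give the E-stilbene, with the aryl triflates tolerated at low temperature.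

Step 13
Reactants: 18 4-[(E)-2-[3,5-bis(benzyloxy)phenyl]ethenyl]-1,2-phenylene bis(trifluoromethanesulfonate)
Product: 19 4-[(2R,3R)-3-[3,5-bis(benzyloxy)phenyl]oxiran-2-yl]-1,2-phenylene bis(trifluoromethanesulfonate)
Conditions: D-fructose-derived Shi ketone (0.3 equiv), Oxone (2KHSO5·KHSO4·K2SO4), K2CO3, Bu4NHSO4, MeCN–dimethoxymethane, aq. Na2B4O7 buffer (pH about 10.5), 0 °C
Reagents that add atoms: potassium peroxymonosulfate (active component of Oxone), [K+].[O-]S(=O)(=O)OO
Why: Shi asymmetric epoxidation: the chiral dioxirane transfers oxygen through a spiro transition state to one face of the E-alkene, which for trans-stilbenes should give the (R,R)-oxirane; the electron-poor and meta-oxygenated aryl groups keep the epoxide stable in the buffer.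

Step 14
Reactants: 19 4-[(2R,3R)-3-[3,5-bis(benzyloxy)phenyl]oxiran-2-yl]-1,2-phenylene bis(trifluoromethanesulfonate), 11 3-(benzyloxy)-5-[(E)-2-[4-(triflyloxy)phenyl]ethenyl]-2-(trimethylsilyl)phenyl trifluoromethanesulfonate
Product: 21 4-[(E)-2-{(2S,3S)-4-(benzyloxy)-3-[3,5-bis(benzyloxy)phenyl]-2-[3,4-bis(triflyloxy)phenyl]-2,3-dihydro-1-benzofuran-6-yl}ethenyl]phenyl trifluoromethanesulfonate, via benzyne 20 (not isolated)
Conditions: 11 (2 equiv, slow addition), CsF, MeCN–toluene (1:1), 4 Å MS, 40 °C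
Reagents that add atoms: none
Why: Proposed new method: the same type of aryne σ-insertion as in step 16 (closest known type: fluoride-induced aryne insertion into the C–O bond of monosubstituted oxiranes): the oxirane oxygen adds to C7a′ of benzyne 20 (distal to the benzyloxy group), the O-aryl oxiranium opens at the carbon bearing the 3,5-bis(benzyloxy)phenyl group because the other benzylic carbon is strongly deactivated by the bis(triflyloxy)phenyl ring, and the C3a′ carbanion collapses there with retention and trans to the C2′ aryl group, so C2′ keeps the epoxide configuration and the (2S,3S) ring should result.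

Step 15
Reactants: 21 4-[(E)-2-{(2S,3S)-4-(benzyloxy)-3-[3,5-bis(benzyloxy)phenyl]-2-[3,4-bis(triflyloxy)phenyl]-2,3-dihydro-1-benzofuran-6-yl}ethenyl]phenyl trifluoromethanesulfonate
Product: 22 4-[(2S,3S)-3-{(2S,3S)-4-(benzyloxy)-3-[3,5-bis(benzyloxy)phenyl]-2-[3,4-bis(triflyloxy)phenyl]-2,3-dihydro-1-benzofuran-6-yl}oxiran-2-yl]phenyl trifluoromethanesulfonate
Conditions: enantiomeric (L-fructose-type) Shi ketone (0.3–0.5 equiv), Oxone (2KHSO5·KHSO4·K2SO4), K2CO3, Bu4NHSO4, MeCN–dimethoxymethane, aq. Na2B4O7 buffer, 0 °C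
Reagents that add atoms: potassium peroxymonosulfate (active component of Oxone), [K+].[O-]S(=O)(=O)OO
Why: Shi epoxidation under reagent control: the enantiomeric ketone should deliver the (S,S)-oxirane, the remote stereocentres of the dihydrobenzofuran having little influence on the E-alkene faces.

Step 16
Reactants: 22 4-[(2S,3S)-3-{(2S,3S)-4-(benzyloxy)-3-[3,5-bis(benzyloxy)phenyl]-2-[3,4-bis(triflyloxy)phenyl]-2,3-dihydro-1-benzofuran-6-yl}oxiran-2-yl]phenyl trifluoromethanesulfonate, 13 3-(benzyloxy)-5-[(E)-2-[4-(benzyloxy)phenyl]ethenyl]-2-(trimethylsilyl)phenyl trifluoromethanesulfonate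
Product: 24 4-[(2R,3R)-4-(benzyloxy)-3-{(2S,3S)-4-(benzyloxy)-3-[3,5-bis(benzyloxy)phenyl]-2-[3,4-bis(triflyloxy)phenyl]-2,3-dihydro-1-benzofuran-6-yl}-6-[(E)-2-[4-(benzyloxy)phenyl]ethenyl]-2,3-dihydro-1-benzofuran-2-yl]phenyl trifluoromethanesulfonate, via benzyne 23 (not isolated)
Conditions: 13 (2.5 equiv, slow addition), CsF, MeCN–toluene (1:1), 4 Å MS, 40 °C
Reagents that add atoms: none
Why: Proposed new method: fluoride removes the silyl group of 13 and triflate leaves to give benzyne 23, whose C7a≡C3a bond is polarised by the inductively withdrawing benzyloxy group on C4, so the oxirane oxygen of 22 adds at C7a and the carbanion develops at C3a; the O-aryl oxiranium then opens at the C–O bond to the carbon carrying the dihydrobenzofuranyl ring (the other benzylic carbon is deactivated by the para-triflyloxy group) and the C3a carbanion collapses onto that carbon, a net insertion of the aryne into one C–O σ-bond (stepwise formal (3+2) annulation). The closest known reaction type is the fluoride-induced insertion of arynes into the C–O bond of monosubstituted oxiranes to give 2,3-dihydrobenzofurans, together with aryne insertions into other polar σ-bonds through onium-type zwitterions; new here are the trans-2,3-diaryl oxirane and the demand for regio- and stereocontrol. The five-membered ring O1–C2–C3–C3a–C7a closes by intramolecular combination of the C3a carbanion with the benzylic C3 cation of the ion pair, a 1,5-zwitterion collapse that is formally 5-endo-tet and therefore proceeds through the ion pair and not by backside displacement. C2 keeps the configuration of the epoxide carbon because its C–O bond is never broken (S in 22 becomes R in 24 only through the change in CIP priorities), and C3 is set by collapse on the face that oxygen leaves and trans to the C2 aryl group, the preferred arrangement even if a free cation intervenes, which should give (2R,3R). The step needs aryne regioselectivity (secured by the C4 benzyloxy group), regioselective C–O cleavage (secured by the triflate on the C2 aryl ring against the para-alkyl-substituted ring on C3) and chemoselectivity for the weakly nucleophilic epoxide oxygen (secured by slow aryne generation in a medium of low proton availability with excess 13).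

Step 17
Reactants: 24 4-[(2R,3R)-4-(benzyloxy)-3-{(2S,3S)-4-(benzyloxy)-3-[3,5-bis(benzyloxy)phenyl]-2-[3,4-bis(triflyloxy)phenyl]-2,3-dihydro-1-benzofuran-6-yl}-6-[(E)-2-[4-(benzyloxy)phenyl]ethenyl]-2,3-dihydro-1-benzofuran-2-yl]phenyl trifluoromethanesulfonate
Product: 25 4-[(2R,3R)-3-{(2S,3S)-2-[3,4-bis(triflyloxy)phenyl]-3-(3,5-dihydroxyphenyl)-4-hydroxy-2,3-dihydro-1-benzofuran-6-yl}-4-hydroxy-6-[(E)-2-(4-hydroxyphenyl)ethenyl]-2,3-dihydro-1-benzofuran-2-yl]phenyl trifluoromethanesulfonate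
Conditions: BCl3, pentamethylbenzene, CH2Cl2, −78 °C; MeOH quench
Reagents that add atoms: none
Why: Lewis-acid cleavage of the five aryl benzyl ethers with pentamethylbenzene as benzyl cation scavenger leaves the alkene and triflates untouched, and the electron-poor C2 aryl groups suppress ionisation of the C2–O bonds, so the four stereocentres should be kept.

Step 18
Reactants: 25 4-[(2R,3R)-3-{(2S,3S)-2-[3,4-bis(triflyloxy)phenyl]-3-(3,5-dihydroxyphenyl)-4-hydroxy-2,3-dihydro-1-benzofuran-6-yl}-4-hydroxy-6-[(E)-2-(4-hydroxyphenyl)ethenyl]-2,3-dihydro-1-benzofuran-2-yl]phenyl trifluoromethanesulfonate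
Product: 26 5-[(2S,3S)-2-(3,4-dihydroxyphenyl)-4-hydroxy-6-{(2R,3R)-4-hydroxy-2-(4-hydroxyphenyl)-6-[(E)-2-(4-hydroxyphenyl)ethenyl]-2,3-dihydro-1-benzofuran-3-yl}-2,3-dihydro-1-benzofuran-3-yl]benzene-1,3-diol
Conditions: aq. Et4NOH, 1,4-dioxane, rt, argon (degassed); then aq. NH4Cl
Reagents that add atoms: none
Why: Hydroxide attacks sulfur of the three aryl triflates (S–O cleavage) at room temperature and releases the phenols without touching the C–O bonds at the stereocentres; exclusion of oxygen protects the polyphenol.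

**Compound list**

1 | 4-bromo-3,5-dihydroxybenzoic acid | OC(=O)c1cc(O)c(Br)c(O)c1 | starting material
2 | 2-bromo-5-(hydroxymethyl)benzene-1,3-diol | OCc1cc(O)c(Br)c(O)c1 | intermediate
3 | 2-bromo-1,3-bis(trimethylsilyloxy)-5-[(trimethylsilyloxy)methyl]benzene | C[Si](C)(C)OCc1cc(O[Si](C)(C)C)c(Br)c(O[Si](C)(C)C)c1 | intermediate
4 | lithium 3-(trimethylsilyloxy)-2-(trimethylsilyl)-5-[(trimethylsilyloxy)methyl]phenoxide | [Li+].[O-]c1cc(CO[Si](C)(C)C)cc(O[Si](C)(C)C)c1[Si](C)(C)C | intermediate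
5 | 3-(trimethylsilyloxy)-2-(trimethylsilyl)-5-[(trimethylsilyloxy)methyl]phenyl trifluoromethanesulfonate | C[Si](C)(C)OCc1cc(O[Si](C)(C)C)c([Si](C)(C)C)c(OS(=O)(=O)C(F)(F)F)c1 | intermediate
6 | 3-hydroxy-5-(hydroxymethyl)-2-(trimethylsilyl)phenyl trifluoromethanesulfonate | OCc1cc(O)c([Si](C)(C)C)c(OS(=O)(=O)C(F)(F)F)c1 | intermediate
7 | 5-formyl-3-hydroxy-2-(trimethylsilyl)phenyl trifluoromethanesulfonate | O=Cc1cc(O)c([Si](C)(C)C)c(OS(=O)(=O)C(F)(F)F)c1 | intermediate
8 | 3-(benzyloxy)-5-formyl-2-(trimethylsilyl)phenyl trifluoromethanesulfonate | O=Cc1cc(OCc2ccccc2)c([Si](C)(C)C)c(OS(=O)(=O)C(F)(F)F)c1 | intermediate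
9 | diethyl (4-hydroxybenzyl)phosphonate | CCOP(=O)(Cc1ccc(O)cc1)OCC | starting material
10 | 4-[(diethoxyphosphoryl)methyl]phenyl trifluoromethanesulfonate | CCOP(=O)(Cc1ccc(OS(=O)(=O)C(F)(F)F)cc1)OCC | intermediate
11 | 3-(benzyloxy)-5-[(E)-2-[4-(triflyloxy)phenyl]ethenyl]-2-(trimethylsilyl)phenyl trifluoromethanesulfonate (aryne precursor for the lower ring) | C[Si](C)(C)c1c(OCc2ccccc2)cc(/C=C/c2ccc(OS(=O)(=O)C(F)(F)F)cc2)cc1OS(=O)(=O)C(F)(F)F | intermediate
12 | diethyl [4-(benzyloxy)benzyl]phosphonate | CCOP(=O)(Cc1ccc(OCc2ccccc2)cc1)OCC | intermediate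
13 | 3-(benzyloxy)-5-[(E)-2-[4-(benzyloxy)phenyl]ethenyl]-2-(trimethylsilyl)phenyl trifluoromethanesulfonate (aryne precursor for the upper ring) | C[Si](C)(C)c1c(OCc2ccccc2)cc(/C=C/c2ccc(OCc3ccccc3)cc2)cc1OS(=O)(=O)C(F)(F)F | intermediate
14 | 3,4-dihydroxybenzaldehyde | O=Cc1ccc(O)c(O)c1 | starting material
15 | 4-formyl-1,2-phenylene bis(trifluoromethanesulfonate) | O=Cc1ccc(OS(=O)(=O)C(F)(F)F)c(OS(=O)(=O)C(F)(F)F)c1 | intermediate
16 | 3,5-bis(benzyloxy)benzyl bromide | BrCc1cc(OCc2ccccc2)cc(OCc2ccccc2)c1 | starting material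
17 | diethyl [3,5-bis(benzyloxy)benzyl]phosphonate | CCOP(=O)(Cc1cc(OCc2ccccc2)cc(OCc2ccccc2)c1)OCC | intermediate
18 | 4-[(E)-2-[3,5-bis(benzyloxy)phenyl]ethenyl]-1,2-phenylene bis(trifluoromethanesulfonate) | FC(F)(F)S(=O)(=O)Oc1ccc(/C=C/c2cc(OCc3ccccc3)cc(OCc3ccccc3)c2)cc1OS(=O)(=O)C(F)(F)F | intermediate
19 | 4-[(2R,3R)-3-[3,5-bis(benzyloxy)phenyl]oxiran-2-yl]-1,2-phenylene bis(trifluoromethanesulfonate) | FC(F)(F)S(=O)(=O)Oc1ccc(cc1OS(=O)(=O)C(F)(F)F)[C@H]1O[C@@H]1c1cc(OCc2ccccc2)cc(OCc2ccccc2)c1 | intermediate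
20 | 3-(benzyloxy)-5-[(E)-2-[4-(triflyloxy)phenyl]ethenyl]benzyne (1,2-didehydrobenzene) | FC(F)(F)S(=O)(=O)Oc1ccc(/C=C/C2=CC#CC(OCc3ccccc3)=C2)cc1 | intermediate
21 | 4-[(E)-2-{(2S,3S)-4-(benzyloxy)-3-[3,5-bis(benzyloxy)phenyl]-2-[3,4-bis(triflyloxy)phenyl]-2,3-dihydro-1-benzofuran-6-yl}ethenyl]phenyl trifluoromethanesulfonate | FC(F)(F)S(=O)(=O)Oc1ccc(/C=C/c2cc(OCc3ccccc3)c3c(c2)O[C@H](c2ccc(OS(=O)(=O)C(F)(F)F)c(OS(=O)(=O)C(F)(F)F)c2)[C@H]3c2cc(OCc4ccccc4)cc(OCc4ccccc4)c2)cc1 | intermediate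
22 | 4-[(2S,3S)-3-{(2S,3S)-4-(benzyloxy)-3-[3,5-bis(benzyloxy)phenyl]-2-[3,4-bis(triflyloxy)phenyl]-2,3-dihydro-1-benzofuran-6-yl}oxiran-2-yl]phenyl trifluoromethanesulfonate | FC(F)(F)S(=O)(=O)Oc1ccc(cc1)[C@@H]1O[C@H]1c1cc(OCc2ccccc2)c2c(c1)O[C@H](c1ccc(OS(=O)(=O)C(F)(F)F)c(OS(=O)(=O)C(F)(F)F)c1)[C@H]2c1cc(OCc2ccccc2)cc(OCc2ccccc2)c1 | intermediate
23 | 3-(benzyloxy)-5-[(E)-2-[4-(benzyloxy)phenyl]ethenyl]benzyne (1,2-didehydrobenzene) | c1ccccc1COc1ccc(/C=C/C2=CC#CC(OCc3ccccc3)=C2)cc1 | intermediate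
24 | 4-[(2R,3R)-4-(benzyloxy)-3-{(2S,3S)-4-(benzyloxy)-3-[3,5-bis(benzyloxy)phenyl]-2-[3,4-bis(triflyloxy)phenyl]-2,3-dihydro-1-benzofuran-6-yl}-6-[(E)-2-[4-(benzyloxy)phenyl]ethenyl]-2,3-dihydro-1-benzofuran-2-yl]phenyl trifluoromethanesulfonate | c1ccccc1COc1ccc(/C=C/c2cc(OCc3ccccc3)c3c(c2)O[C@@H](c2ccc(OS(=O)(=O)C(F)(F)F)cc2)[C@@H]3c2cc(OCc3ccccc3)c3c(c2)O[C@H](c2ccc(OS(=O)(=O)C(F)(F)F)c(OS(=O)(=O)C(F)(F)F)c2)[C@H]3c2cc(OCc4ccccc4)cc(OCc4ccccc4)c2)cc1 | intermediate
25 | 4-[(2R,3R)-3-{(2S,3S)-2-[3,4-bis(triflyloxy)phenyl]-3-(3,5-dihydroxyphenyl)-4-hydroxy-2,3-dihydro-1-benzofuran-6-yl}-4-hydroxy-6-[(E)-2-(4-hydroxyphenyl)ethenyl]-2,3-dihydro-1-benzofuran-2-yl]phenyl trifluoromethanesulfonate | Oc1ccc(/C=C/c2cc(O)c3c(c2)O[C@@H](c2ccc(OS(=O)(=O)C(F)(F)F)cc2)[C@@H]3c2cc(O)c3c(c2)O[C@H](c2ccc(OS(=O)(=O)C(F)(F)F)c(OS(=O)(=O)C(F)(F)F)c2)[C@H]3c2cc(O)cc(O)c2)cc1 | intermediate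
26 | 5-[(2S,3S)-2-(3,4-dihydroxyphenyl)-4-hydroxy-6-{(2R,3R)-4-hydroxy-2-(4-hydroxyphenyl)-6-[(E)-2-(4-hydroxyphenyl)ethenyl]-2,3-dihydro-1-benzofuran-3-yl}-2,3-dihydro-1-benzofuran-3-yl]benzene-1,3-diol | Oc1ccc(/C=C/c2cc(O)c3c(c2)O[C@@H](c2ccc(O)cc2)[C@@H]3c2cc(O)c3c(c2)O[C@H](c2ccc(O)c(O)c2)[C@H]3c2cc(O)cc(O)c2)cc1 | target

**Step count and risks**

Total step count: 18. Longest linear sequence: 11 steps (1 → 2 → 3 → 6 → 7 → 8 → 11 → 21 → 22 → 24 → 25 → 26; steps 1, 2, 3, 4, 5, 7, 14, 15, 16, 17, 18).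

Steps most likely to fail:

1. Step 16 (Proposed new method). What may go wrong: the weakly nucleophilic, hindered epoxide oxygen loses the competition for the aryne, the aryl anion is protonated before ring closure, or the oxiranium opens at the wrong benzylic C–O bond. The fallback uses known chemistry, sets out from 21 and 13 and comes back at 24. Ozonolysis of the stilbene double bond of 21 (O3, CH2Cl2–MeOH, −78 °C; Me2S) should give (2S,3S)-4-(benzyloxy)-3-[3,5-bis(benzyloxy)phenyl]-2-[3,4-bis(triflyloxy)phenyl]-2,3-dihydro-1-benzofuran-6-carbaldehyde F1 together with 4-formylphenyl triflate. Pinnick oxidation (NaClO2, NaH2PO4, 2-methyl-2-butene) converts F1 into the corresponding 6-carboxylic acid F2. Benzyne 23, released from 13 with CsF in THF at 100–125 °C, inserts into the C–O bond of the carboxylic acid (O-arylation at C7a, then acyl transfer to the C3a carbanion, a known aryne reaction) and gives the ortho-hydroxyaryl ketone F3, which already holds the O1–C7a and C3a–C3 bonds. NaBH4 reduces F3 to the ortho-hydroxybenzhydrol F4. The 4-formylphenyl triflate from the ozonolysis is reduced (NaBH4) to 4-(hydroxymethyl)phenyl trifluoromethanesulfonate F5 and converted with (2R,5R)-2,5-dimethylthiolane and HBF4·OEt2 into the sulfonium salt (2R,5R)-2,5-dimethyl-1-[4-(triflyloxy)benzyl]thiolan-1-ium tetrafluoroborate F6. With Cs2CO3 in CH2Cl2, F4 releases its ortho-quinone methide and F6 its ylide, and a sulfur-ylide (4+1) annulation (conjugate addition at C3, then displacement of the sulfide by the phenoxide at C2) should close the trans ring and arrive at 24. The C2-symmetric sulfide controls the absolute sense, and its enantiomer would be chosen on a model substrate.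

2. Step 14 (Proposed new method). What may go wrong: low conversion because aryne oligomerisation or fluoride capture outruns attack by the epoxide oxygen, or Meinwald-type rearrangement of the oxiranium. The fallback uses known chemistry, sets out from 11 and 15 and comes back at 21. Benzyne 20 from 11 (CsF, THF, 100–125 °C) is inserted into the C–O bond of commercial 3,5-bis(benzyloxy)benzoic acid to give 4-[(E)-2-[3-(benzyloxy)-4-[3,5-bis(benzyloxy)benzoyl]-5-hydroxyphenyl]ethenyl]phenyl trifluoromethanesulfonate F7, and NaBH4 then gives the ortho-hydroxybenzhydrol F8. Aldehyde 15 is reduced (NaBH4) to 4-(hydroxymethyl)-1,2-phenylene bis(trifluoromethanesulfonate) F9 and converted with (2S,5S)-2,5-dimethylthiolane and HBF4·OEt2 into (2S,5S)-1-[3,4-bis(triflyloxy)benzyl]-2,5-dimethylthiolan-1-ium tetrafluoroborate F10. The base-mediated (4+1) annulation (Cs2CO3, CH2Cl2) of the quinone methide from F8 with the ylide from F10 should give the trans ring of 21. The enantiomeric sulfide is used because the lower ring has the opposite absolute sense.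

3. Step 18. What may go wrong: oxidative degradation, or base-induced opening of the C2–O bonds through quinone methides, of the fully liberated polyphenolate while three triflates are hydrolysed. The fallback reverses the order of the two deprotections, sets out from 24 and comes back at 26. The three triflates of 24 are hydrolysed first (aq. Et4NOH, 1,4-dioxane, rt), while the resorcinol-type and stilbene oxygens are still benzylated and the substrate is far less electron-rich, which gives the penta-O-benzyl triphenol 4-[(2S,3S)-4-(benzyloxy)-6-{(2R,3R)-4-(benzyloxy)-6-[(E)-2-[4-(benzyloxy)phenyl]ethenyl]-2-(4-hydroxyphenyl)-2,3-dihydro-1-benzofuran-3-yl}-3-[3,5-bis(benzyloxy)phenyl]-2,3-dihydro-1-benzofuran-2-yl]benzene-1,2-diol F11. The benzyl ethers are then removed last under non-basic conditions (BCl3, pentamethylbenzene, CH2Cl2, −78 °C) to give 26.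

**Further compounds**

F1 | step 16 | (2S,3S)-4-(benzyloxy)-3-[3,5-bis(benzyloxy)phenyl]-2-[3,4-bis(triflyloxy)phenyl]-2,3-dihydro-1-benzofuran-6-carbaldehyde | O=Cc1cc(OCc2ccccc2)c2c(c1)O[C@H](c1ccc(OS(=O)(=O)C(F)(F)F)c(OS(=O)(=O)C(F)(F)F)c1)[C@H]2c1cc(OCc2ccccc2)cc(OCc2ccccc2)c1
F2 | step 16 | (2S,3S)-4-(benzyloxy)-3-[3,5-bis(benzyloxy)phenyl]-2-[3,4-bis(triflyloxy)phenyl]-2,3-dihydro-1-benzofuran-6-carboxylic acid | OC(=O)c1cc(OCc2ccccc2)c2c(c1)O[C@H](c1ccc(OS(=O)(=O)C(F)(F)F)c(OS(=O)(=O)C(F)(F)F)c1)[C@H]2c1cc(OCc2ccccc2)cc(OCc2ccccc2)c1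
F3 | step 16 | {2-(benzyloxy)-4-[(E)-2-[4-(benzyloxy)phenyl]ethenyl]-6-hydroxyphenyl}{(2S,3S)-4-(benzyloxy)-3-[3,5-bis(benzyloxy)phenyl]-2-[3,4-bis(triflyloxy)phenyl]-2,3-dihydro-1-benzofuran-6-yl}methanone | c1ccccc1COc1ccc(/C=C/c2cc(O)c(C(=O)c3cc(OCc4ccccc4)c4c(c3)O[C@H](c3ccc(OS(=O)(=O)C(F)(F)F)c(OS(=O)(=O)C(F)(F)F)c3)[C@H]4c3cc(OCc5ccccc5)cc(OCc5ccccc5)c3)c(OCc3ccccc3)c2)cc1
F4 | step 16 | {2-(benzyloxy)-4-[(E)-2-[4-(benzyloxy)phenyl]ethenyl]-6-hydroxyphenyl}{(2S,3S)-4-(benzyloxy)-3-[3,5-bis(benzyloxy)phenyl]-2-[3,4-bis(triflyloxy)phenyl]-2,3-dihydro-1-benzofuran-6-yl}methanol (mixture of carbinol epimers) | c1ccccc1COc1ccc(/C=C/c2cc(O)c(C(O)c3cc(OCc4ccccc4)c4c(c3)O[C@H](c3ccc(OS(=O)(=O)C(F)(F)F)c(OS(=O)(=O)C(F)(F)F)c3)[C@H]4c3cc(OCc5ccccc5)cc(OCc5ccccc5)c3)c(OCc3ccccc3)c2)cc1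
F5 | step 16 | 4-(hydroxymethyl)phenyl trifluoromethanesulfonate | OCc1ccc(OS(=O)(=O)C(F)(F)F)cc1
F6 | step 16 | (2R,5R)-2,5-dimethyl-1-[4-(triflyloxy)benzyl]thiolan-1-ium tetrafluoroborate | C[C@@H]1CC[C@@H](C)[S+]1Cc1ccc(OS(=O)(=O)C(F)(F)F)cc1.F[B-](F)(F)F
F7 | step 14 | 4-[(E)-2-[3-(benzyloxy)-4-[3,5-bis(benzyloxy)benzoyl]-5-hydroxyphenyl]ethenyl]phenyl trifluoromethanesulfonate | FC(F)(F)S(=O)(=O)Oc1ccc(/C=C/c2cc(O)c(C(=O)c3cc(OCc4ccccc4)cc(OCc4ccccc4)c3)c(OCc3ccccc3)c2)cc1
F8 | step 14 | 4-[(E)-2-[3-(benzyloxy)-4-{[3,5-bis(benzyloxy)phenyl](hydroxy)methyl}-5-hydroxyphenyl]ethenyl]phenyl trifluoromethanesulfonate (racemic carbinol) | FC(F)(F)S(=O)(=O)Oc1ccc(/C=C/c2cc(O)c(C(O)c3cc(OCc4ccccc4)cc(OCc4ccccc4)c3)c(OCc3ccccc3)c2)cc1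
F9 | step 14 | 4-(hydroxymethyl)-1,2-phenylene bis(trifluoromethanesulfonate) | OCc1ccc(OS(=O)(=O)C(F)(F)F)c(OS(=O)(=O)C(F)(F)F)c1
F10 | step 14 | (2S,5S)-1-[3,4-bis(triflyloxy)benzyl]-2,5-dimethylthiolan-1-ium tetrafluoroborate | C[C@H]1CC[C@H](C)[S+]1Cc1ccc(OS(=O)(=O)C(F)(F)F)c(OS(=O)(=O)C(F)(F)F)c1.F[B-](F)(F)F
F11 | step 18 | 4-[(2S,3S)-4-(benzyloxy)-6-{(2R,3R)-4-(benzyloxy)-6-[(E)-2-[4-(benzyloxy)phenyl]ethenyl]-2-(4-hydroxyphenyl)-2,3-dihydro-1-benzofuran-3-yl}-3-[3,5-bis(benzyloxy)phenyl]-2,3-dihydro-1-benzofuran-2-yl]benzene-1,2-diol | c1ccccc1COc1ccc(/C=C/c2cc(OCc3ccccc3)c3c(c2)O[C@@H](c2ccc(O)cc2)[C@@H]3c2cc(OCc3ccccc3)c3c(c2)O[C@H](c2ccc(O)c(O)c2)[C@H]3c2cc(OCc4ccccc4)cc(OCc4ccccc4)c2)cc1
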